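The data come from a simulation from invented constants; the scatter is artificial.

The flask is read at 6.0 min, and the earlier runs have gone flat by their last readings, so the question is where Qb has gone.

| flask | Qa | Qb | remark | time |
|---|---|---|---|---|
| west | 0.80 M | 0.80 equiv | run made earlier |  |
| south-east | 0.80 M | 1.8 equiv | run made earlier |  |
| south | 0.40 M | 1.2 equiv | run made earlier |  |
| flask | 0.80 M | 1.20 equiv |  | 6.0 min |

- west (time / min: Qa / %, Qe / %): 1.00: 78.2, 16.0; 2.00: 76.6, 16.5; 3.00: 76.3, 17.7; 4.00: 76.2, 17.9; 5.00: 75.9, 18.1
- south-east (time / min: Qa / %, Qe / %): 0.417: 68.6, 20.0; 0.667: 61.8, 22.8; 1.33: 55.2, 22.3; 2.50: 54.0, 23.0; 5.00: 54.8, 23.2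
- south (time / min: Qa / %, Qe / %): 0.417: 87.6, 10.4; 1.33: 79.3, 16.6; 2.00: 77.4, 16.6; 3.00: 77.3, 16.6; 5.00: 76.7, 17.2

(scatter of a reading: 0.5 percentage points)

- the reaction counts as stopped when no species that holds the Qa changes by six tenths of a point or more over the second half of the time

- the state of affairs at 6.0 min: stopped, and by what, or still going (all of Qa has reacted / forward and back rates have come level / Qb has run out first / it is still moving)
- part of the Qa gone at 6.0 min
- the Qe standing at 6.0 min, as a percentage of the Qa charged
- the Qf standing at 6.0 min, as a percentage of the Qa charged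

Read the last row of each table, taking Qf as what Qa and Qe leave of the charge; Qe holds one exchanged ligand and Qf two. The west run has then put 0.241 M of its 0.640 M of Qb into the complex, yet [Qa] stands still at 75.9%. The south-east run, charged with more Qb, stands lower, at 54.8%.

So the unaccounted Qb is taken as lost on a path of its own. If Qa and that path both run in step with [Qb], one ratio should hold. The west, south-east and south rows give 0.691 L mol⁻¹, 0.667 L mol⁻¹ and 0.732 L mol⁻¹, with a mean of 0.696 L mol⁻¹. This mean is the share ratio: the logarithm of Qa charged over Qa standing, divided by the [Qb] lost elsewhere.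

Qb taken up per Qa gone reads 1.25 in the west run and 1.49 in the south-east run. The flask's charge lies 0.400 of the way between them, which gives 1.34 and a first answer of 32.5% of Qa gone. Put back through the share ratio, that answer becomes 34.6%, and a second round gives 33.6%. The same line puts Qe at 20.1%, which leaves 13.5% for Qf.

The forecast holds that “Qb seems to decay by a first-order side reaction” and gives: Qb has run out first, 33.6% gone, 21.5% Qe, 12.1% Qf. The reckoning here has about the same Qa gone, less Qe and more Qf.

The flask gives: Qb has run out first, 33.3% gone, 21.0% Qe, 11.0% Qf.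

    Qb → Qd (k = 0.0230 s⁻¹)
    Qe + Qb → Qc + Qf (k = 0.0370 L mol⁻¹ s⁻¹)
    Qa + Qb → Qc + Qe (k = 0.0160 L mol⁻¹ s⁻¹)
    Qg + Qb → Qc + Qh (k = 0.00810 L mol⁻¹ s⁻¹)
    Qf + Qb → Qc + Qg (k = 0.0130 L mol⁻¹ s⁻¹)

In the flask at 6.00 min, Qb, the limiting reagent, stands at 0% of its charge against 67% of its charge for Qa. The logarithm of the flask's Qa charged over Qa standing, divided by its 0.583 M of Qd, makes a share ratio of 0.695 L mol⁻¹. A neighbour charged with 0.300 equiv of Qb, other settings as in the flask, starts on the same line, carried below the west charge, at 13.5%, with 1.13 Qb per Qa. Two rounds with 0.696 L mol⁻¹ give 7.86%, then 11.1%. The neighbour itself loses 9.97% of its Qa, and its Qb stands at 0%.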